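The aryl–C1′ bond is cut first. C11–OH and C4–H are then taken back by re-closing C6–C11, which turns the eudesm-5-en-11-ol into a 6,11-cycloeudesm-4-ene (maaliane skeleton). Further cuts are ring A by [4+2] (C1–C10, C2–C3), C4–C5 (cross-coupling) and C1′–C2′ (sulfone carbanion plus aldehyde).
In the forward direction, ring B and the cyclopropane come from (S)-carvone and ring A closes by a Diels–Alder reaction. The side chain then grows on a sulfone at C2′, the complete masked arene is joined, and the cyclopropane is opened last to give C5=C6 and C11–OH.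
The union is possible because C1′ is a CH between C2′ and C1–H of ring A. C2′ is a CH2 that can carry a sulfonyl group, so C1′=C2′ becomes an acceptor. The ring neighbours of C1 differ as much as possible: quaternary C10 with its axial CH3 against the CH2 C2.
C7 comes from (S)-carvone. The C6–C7–C11 ring blocks the α face and sets C10 (cycloaddition), C1 (hydrogenation) and C4 (protonation). C1 sets C1′ through A1,3 strain when the aryl group arrives last.

Key step: step 13

Locants: the decalin carries eudesmane numbers (C1 = ring CH with the side chain, C4 = CH–CH3, C5=C6, C7 = CH–C11, C10 = quaternary C). C1′ is the benzylic CH, C2′ its CH2 and C3′ the isobutyl CH. α is the face of C10–CH3 and β the opposite face.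
Assumption: 2,4,6-trihydroxybenzene-1,3-dicarbaldehyde is taken as a purchasable starting material.

Step 1
Reactants: 1 (S)-(+)-carvone
Product: 2 (2S,5S)-dihydrocarvone
Conditions: Zn, KOH, MeOH–H2O, reflux
Reagents that add atoms: none
Why: Dissolving-metal conjugate reduction takes only the enone C=C and leaves the isopropenyl group; the new centre (trans isomer favoured) is erased in step 4.

Step 2
Reactants: 2 (2S,5S)-dihydrocarvone
Product: 3 (2S,5S)-5-(2-chloropropan-2-yl)-2-methylcyclohexan-1-one
Conditions: HCl (g), Et2O, 0 °C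
Reagents that add atoms: hydrogen chloride, Cl
Why: Markovnikov hydrochlorination of the 1,1-disubstituted alkene gives the tertiary chloride, the classical entry to carone.

Step 3
Reactants: 3 (2S,5S)-5-(2-chloropropan-2-yl)-2-methylcyclohexan-1-one
Product: 4 (1R,3S,6S)-3,7,7-trimethylbicyclo[4.1.0]heptan-2-one (carone)
Conditions: KOH, MeOH, 0 °C to rt
Reagents that add atoms: none
Why: Enolisation towards C6 and 3-exo-tet displacement of chloride (1,3-elimination) close the necessarily cis-fused cyclopropane on the face fixed by C7; the C3 epimer is harmless.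

Step 4
Reactants: 4 carone
Product: 5 (1R,6S)-3,7,7-trimethylbicyclo[4.1.0]hept-2-en-2-yl trifluoromethanesulfonate
Conditions: KHMDS, THF, −78 °C; PhNTf2, −78 to 0 °C
Reagents that add atoms: N-phenylbis(trifluoromethanesulfonimide), O=S(=O)(N(c1ccccc1)S(=O)(=O)C(F)(F)F)C(F)(F)F
Why: Only C10–H can be enolised because C6 is a cyclopropane CH, so O-triflation gives the tetrasubstituted enol triflate as one regioisomer.

Step 5
Reactants: 5 enol triflate; 6 isopropenylboronic acid pinacol ester
Product: 7 (1R,6S)-3,7,7-trimethyl-2-(prop-1-en-2-yl)bicyclo[4.1.0]hept-2-ene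
Conditions: Pd(dppf)Cl2 (cat.), K3PO4, dioxane–H2O, 60 °C
Reagents that add atoms: none
Why: Suzuki–Miyaura coupling of a vinyl triflate with an alkenylboronate forms C4–C5 and leaves the ring alkene in place.

Step 6
Reactants: 7 diene; 8 methyl propiolate
Product: 9 methyl (6R,7S,10S)-6,11-cycloeudesma-1,4-diene-1-carboxylate
Conditions: toluene, BHT (cat.), 110 °C, sealed tube
Reagents that add atoms: none
Why: Thermal Diels–Alder reaction with an acetylenic ester, known to build angular methyl centres from 1-vinyl-2-methylcyclohexenes; C3 (largest HOMO coefficient) bonds to the alkyne CH and C10 to the ester-bearing carbon (ortho/para rule), and attack anti to the gem-dimethylcyclopropane places C10–CH3 on the face of C11.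

Step 7
Reactants: 9 dienoate
Product: 10 methyl (1S,6R,7S,10R)-6,11-cycloeudesm-4-ene-1-carboxylate
Conditions: H2 (1 atm), Pd/C, EtOAc, rt, stopped after one equivalent
Reagents that add atoms: none
Why: Heterogeneous hydrogenation saturates only the trisubstituted enoate C1=C2 (C4=C5 is tetrasubstituted) by syn delivery from the β face, away from C10–CH3 and the cyclopropane, which sets C1.

Step 8
Reactants: 10 saturated ester
Product: 11 (1S,6R,7S,10R)-6,11-cycloeudesm-4-ene-1-carbaldehyde
Conditions: DIBAL-H (1.05 equiv), CH2Cl2, −78 °C; Rochelle salt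
Reagents that add atoms: none
Why: Partial DIBAL-H reduction of the hindered ester stops at the aluminium hemiacetal at −78 °C and gives the aldehyde without disturbing C1.

Step 9
Reactants: 12 sodium benzenesulfinate; 13 1-iodo-2-methylpropane
Product: 14 isobutyl phenyl sulfone
Conditions: DMF, 80 °C
Reagents that add atoms: none
Why: SN2 S-alkylation of the sulfinate gives the sulfone.

Step 10
Reactants: 14 isobutyl phenyl sulfone; 11 aldehyde
Product: 15 β-acetoxy sulfone, 1-[(1S,6R,7S,10R)-6,11-cycloeudesm-4-en-1-yl]-3-methyl-2-(phenylsulfonyl)butyl acetate (mixture at C1′ and C2′)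
Conditions: 14, n-BuLi, THF, −78 °C; 11; Ac2O, −78 °C to rt
Reagents that add atoms: acetic anhydride, CC(=O)OC(C)=O
Why: Julia-type addition of the α-sulfonyl carbanion to the aldehyde forms C1′–C2′ and acetylation in the flask blocks the retro-addition; both new centres are erased in step 13.

Step 11
Reactants: 16 2,4,6-trihydroxybenzene-1,3-dicarbaldehyde
Product: 17 2,4,6-tris(methoxymethoxy)benzene-1,3-dicarbaldehyde
Conditions: NaH, MOMCl, DMF, 0 °C to rt
Reagents that add atoms: chloromethyl methyl ether, COCCl
Why: Williamson-type O-alkylation protects the three phenols as base-stable, acid-labile MOM ethers.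

Step 12
Reactants: 17 tris-MOM dialdehyde
Product: 18 2,4-bis(dimethoxymethyl)-1,3,5-tris(methoxymethoxy)benzene
Conditions: HC(OMe)3, MeOH, PPTS (cat.), rt
Reagents that add atoms: trimethyl orthoformate, COC(OC)OC
Why: Mild acid-catalysed acetalisation driven by the orthoformate masks both aldehydes against organolithium reagents.

Step 13
Reactants: 18 masked arene; 15 β-acetoxy sulfone
Product: 22 (1′S)-aryl sulfone, 6,11-cycloeudesm-4-ene carrying at C1 the group CH(aryl)–CH(SO2Ph)–CH(CH3)2 (mixture at C2′), via aryllithium 19 (not isolated), via vinyl sulfone 20 (not isolated), via lithiated sulfone 21 (not isolated)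
Conditions: 18 (2.3 equiv), n-BuLi (2.2 equiv), THF, 0 °C; 15, −78 to −20 °C; aq NH4Cl
Reagents that add atoms: n-butyllithium, [Li]CCCC (lithium stays only in 19 and 21)
Why: Directed ortho-lithiation of 18 at its only ring C–H, between two OMOM groups, gives 19; one equivalent removes C2′–H of 15 so that acetate leaves (E1cB) and 20 forms at low temperature, a second equivalent adds to C1′ to give 21, and the quench protonates C2′. The closest known reaction type is the heteroconjugate addition of organolithiums to β-substituted vinyl sulfones, including its elimination–addition variant from β-acyloxy sulfones. No ring is closed. C1′ is the only lasting new stereocentre: the C2′ substituent that lies cis to C1 forces C1–H to eclipse C1′=C2′ (A1,3 strain), C10 with its axial CH3 then covers one face, and the aryl group enters from the C2 side, which gives 1′S for either alkene geometry, while the C2′ mixture is erased in step 14. The step needs 1,4-addition to outrun γ-deprotonation (C1–H, C3′–H) and attack at the acetate carbonyl; both γ-hydrogens are tertiary and shielded, the chelated di-ortho-substituted aryllithium is slow towards C=O, and the tetrasubstituted alkene, the cyclopropane, the MOM ethers and the acetals are inert to it.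

Step 14
Reactants: 22 aryl sulfone
Product: 23 (1R,6R,7S,10R,1′S)-1-{1-[3,5-bis(dimethoxymethyl)-2,4,6-tris(methoxymethoxy)phenyl]-3-methylbutyl}-6,11-cycloeudesm-4-ene
Conditions: Na/Hg (6%), Na2HPO4, MeOH–THF, −20 °C to rt
Reagents that add atoms: none
Why: Buffered sodium-amalgam desulfonylation replaces C–S by C–H at C2′ and completes the isobutyl group without reducing acetals, MOM ethers, the alkene or the cyclopropane.

Step 15
Reactants: 23 masked maaliene
Product: 24 target, (1R,4R,7S,10R,1′S)-1-[1-(3,5-diformyl-2,4,6-trihydroxyphenyl)-3-methylbutyl]eudesm-5-en-11-ol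
Conditions: 0.5 M H2SO4 (aq)–THF, rt
Reagents that add atoms: water, O
Why: Aqueous acid hydrolyses the two acetals and three MOM ethers and protonates C4 of the tetrasubstituted vinylcyclopropane from the β face, anti to the C6–C11 bond and to C10–CH3 (sets C4), after which the cyclopropylcarbinyl cation at C5 opens to C5=C6 and the tertiary C11 cation that water captures (cyclopropylcarbinyl–homoallyl rearrangement, as in the acid hydration of 2-carene).

Compound list
1 | (S)-(+)-carvone | CC1=CC[C@@H](CC1=O)C(C)=C | starting material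
2 | (2S,5S)-dihydrocarvone | C[C@H]1CC[C@@H](CC1=O)C(C)=C | intermediate
3 | (2S,5S)-5-(2-chloropropan-2-yl)-2-methylcyclohexan-1-one | C[C@H]1CC[C@@H](CC1=O)C(C)(C)Cl | intermediate
4 | (1R,3S,6S)-carone | C[C@H]1CC[C@H]2[C@@H](C1=O)C2(C)C | intermediate
5 | (1R,6S)-3,7,7-trimethylbicyclo[4.1.0]hept-2-en-2-yl triflate | CC1=C(OS(=O)(=O)C(F)(F)F)[C@@H]2[C@H](CC1)C2(C)C | intermediate
6 | isopropenylboronic acid pinacol ester | C=C(C)B1OC(C)(C)C(C)(C)O1 | starting material
7 | (1R,6S)-3,7,7-trimethyl-2-(prop-1-en-2-yl)bicyclo[4.1.0]hept-2-ene | CC1=C(C(C)=C)[C@@H]2[C@H](CC1)C2(C)C | intermediate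
8 | methyl propiolate | C#CC(=O)OC | starting material
9 | methyl (6R,7S,10S)-6,11-cycloeudesma-1,4-diene-1-carboxylate | COC(=O)C1=CCC(C)=C2[C@@H]3[C@H](CC[C@@]21C)C3(C)C | intermediate
10 | methyl (1S,6R,7S,10R)-6,11-cycloeudesm-4-ene-1-carboxylate | COC(=O)[C@H]1CCC(C)=C2[C@@H]3[C@H](CC[C@@]21C)C3(C)C | intermediate
11 | (1S,6R,7S,10R)-6,11-cycloeudesm-4-ene-1-carbaldehyde | O=C[C@H]1CCC(C)=C2[C@@H]3[C@H](CC[C@@]21C)C3(C)C | intermediate
12 | sodium benzenesulfinate | [Na+].[O-]S(=O)c1ccccc1 | starting material
13 | 1-iodo-2-methylpropane | CC(C)CI | starting material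
14 | isobutyl phenyl sulfone | CC(C)CS(=O)(=O)c1ccccc1 | intermediate
15 | β-acetoxy sulfone (mixture at C1′ and C2′) | CC(C)C(C(OC(C)=O)[C@H]1CCC(C)=C2[C@@H]3[C@H](CC[C@@]21C)C3(C)C)S(=O)(=O)c1ccccc1 | intermediate
16 | 2,4,6-trihydroxybenzene-1,3-dicarbaldehyde | O=Cc1c(O)cc(O)c(C=O)c1O | starting material
17 | 2,4,6-tris(methoxymethoxy)benzene-1,3-dicarbaldehyde | O=Cc1c(OCOC)cc(OCOC)c(C=O)c1OCOC | intermediate
18 | 2,4-bis(dimethoxymethyl)-1,3,5-tris(methoxymethoxy)benzene | COC(OC)c1c(OCOC)cc(OCOC)c(C(OC)OC)c1OCOC | intermediate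
19 | aryllithium from 18 | [Li]c1c(OCOC)c(C(OC)OC)c(OCOC)c(C(OC)OC)c1OCOC | intermediate
20 | vinyl sulfone (drawn E; the Z isomer reacts alike) | CC(C)/C(S(=O)(=O)c4ccccc4)=C\[C@H]1CCC(C)=C2[C@@H]3[C@H](CC[C@@]21C)C3(C)C | intermediate
21 | lithiated sulfone adduct | CC(C)C([Li])(S(=O)(=O)c4ccccc4)[C@H](c5c(OCOC)c(C(OC)OC)c(OCOC)c(C(OC)OC)c5OCOC)[C@H]1CCC(C)=C2[C@@H]3[C@H](CC[C@@]21C)C3(C)C | intermediate
22 | (1′S)-aryl sulfone (mixture at C2′) | CC(C)C(S(=O)(=O)c4ccccc4)[C@H](c5c(OCOC)c(C(OC)OC)c(OCOC)c(C(OC)OC)c5OCOC)[C@H]1CCC(C)=C2[C@@H]3[C@H](CC[C@@]21C)C3(C)C | intermediate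
23 | masked maaliene | CC(C)C[C@H](c5c(OCOC)c(C(OC)OC)c(OCOC)c(C(OC)OC)c5OCOC)[C@H]1CCC(C)=C2[C@@H]3[C@H](CC[C@@]21C)C3(C)C | intermediate
24 | target CNP0108656.4 | CC(C)C[C@H](c1c(O)c(C=O)c(O)c(C=O)c1O)[C@H]1CC[C@@H](C)C2=C[C@@H](C(C)(C)O)CC[C@@]21C | target

Total step count: 15. Longest linear sequence: 12 (steps 1–8, 10, 13, 14, 15).

Steps most likely to fail

**Step 13.** The C–C bond formation between two congested carbons may be so slow that γ-deprotonation, attack at the acetate followed by retro-addition, or loss of facial control takes over.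
- The fallback sets out from 11 and returns at 23.
- Wittig olefination of 11 with 1-(triphenylphosphoranylidene)propan-2-one gives the unhindered (E)-enone F1.
- Copper(I)-mediated 1,4-addition of 19 (CuBr·SMe2, THF, −78 to −20 °C) is non-basic and is the reaction class established for 2,6-dialkoxyaryl copper reagents. It gives the β-aryl methyl ketone F2 by the same facial argument.
- Methylenation (Ph3P=CH2) gives the 1,1-disubstituted alkene F3.
- Hydrogenation with Wilkinson's catalyst, which leaves the tetrasubstituted alkene alone, gives 23.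

**Step 6.** Bond formation at the tetrasubstituted diene terminus may be too slow, so that a thermal [1,5]-hydrogen shift of the diene, polymerisation of the alkyne or erosion of regioselectivity competes.
- The fallback sets out from 5 and returns at 9.
- Carbonylative Stille coupling of 5 (CO, Me4Sn, Pd(PPh3)4, LiCl) gives the methyl ketone F4.
- TBSOTf/Et3N gives the 2-silyloxydiene F5. Its raised HOMO lets the cycloaddition with 8 run well below 100 °C with the same (para) orientation, giving the silyl enol ether F6.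
- CsF/PhNTf2 converts F6 into the enol triflate F7.
- Suzuki methylation (MeB(OH)2, Pd(dppf)Cl2, K3PO4) gives 9.

**Step 15.** Several things may go wrong. The C11 cation may lose a proton, the product alcohol may re-ionise, or protonation may occur at C5 or from the α face. The acid strength needed for deprotection may also not match that tolerated by the tertiary alcohol.
- The fallback sets out from 23 and returns at 24, and replaces the cation by a radical.
- Mukaiyama-type hydration (Mn(dpm)3 cat., PhSiH3, O2, i-PrOH, 0 °C) delivers H to C4 from the open β face.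
- The cyclopropylcarbinyl radical at C5 opens, and O2 traps the C11 radical to give the hydroperoxide F8.
- PPh3 reduces F8 to the masked alcohol F9.
- A separate, milder hydrolysis (aq AcOH–THF) then removes acetals and MOM ethers to give 24.

Further compounds
F1 | step 13 | (E)-4-[(1R,6R,7S,10R)-6,11-cycloeudesm-4-en-1-yl]but-3-en-2-one | CC(=O)/C=C/[C@H]1CCC(C)=C2[C@@H]3[C@H](CC[C@@]21C)C3(C)C
F2 | step 13 | (4S)-4-aryl-4-(6,11-cycloeudesm-4-en-1-yl)butan-2-one | CC(=O)C[C@H](c5c(OCOC)c(C(OC)OC)c(OCOC)c(C(OC)OC)c5OCOC)[C@H]1CCC(C)=C2[C@@H]3[C@H](CC[C@@]21C)C3(C)C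
F3 | step 13 | methallyl analogue of 23 | C=C(C)C[C@H](c5c(OCOC)c(C(OC)OC)c(OCOC)c(C(OC)OC)c5OCOC)[C@H]1CCC(C)=C2[C@@H]3[C@H](CC[C@@]21C)C3(C)C
F4 | step 6 | 1-[(1R,6S)-3,7,7-trimethylbicyclo[4.1.0]hept-2-en-2-yl]ethan-1-one | CC1=C(C(C)=O)[C@@H]2[C@H](CC1)C2(C)C
F5 | step 6 | 2-silyloxydiene from F4 | CC1=C(C(=C)O[Si](C)(C)C(C)(C)C)[C@@H]2[C@H](CC1)C2(C)C
F6 | step 6 | cycloadduct with C4–OTBS | COC(=O)C1=CCC(O[Si](C)(C)C(C)(C)C)=C2[C@@H]3[C@H](CC[C@@]21C)C3(C)C
F7 | step 6 | C4 enol triflate | COC(=O)C1=CCC(OS(=O)(=O)C(F)(F)F)=C2[C@@H]3[C@H](CC[C@@]21C)C3(C)C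
F8 | step 15 | masked eudesm-5-ene 11-hydroperoxide | CC(C)C[C@H](c5c(OCOC)c(C(OC)OC)c(OCOC)c(C(OC)OC)c5OCOC)[C@H]1CC[C@@H](C)C2=C[C@@H](C(C)(C)OO)CC[C@@]21C
F9 | step 15 | masked eudesm-5-en-11-ol | CC(C)C[C@H](c5c(OCOC)c(C(OC)OC)c(OCOC)c(C(OC)OC)c5OCOC)[C@H]1CC[C@@H](C)C2=C[C@@H](C(C)(C)O)CC[C@@]21C
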